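## The problem

Germacrane numbering is used. C1 is the ring ketone, C2 the furanone CH and C3 the O-bearing furanone carbon. C4 (bearing C15)=C5 is the alkene, C6 the lactone carbinol, then C7, C8 (isobutyrate) and C9 (OH). C10 bears C14 and the ether O, C11=C13 is the methylene and C12 the lactone carbonyl.

- **Ring system.** The core is a ten-membered carbocycle C1–C10 bridged by an oxygen between C3 and C10. The planar 3(2H)-furanone ring (O, C3, C2, C1, C10) holds C2=C3 as an E-alkene of the large ring, directly next to the Z-alkene C4=C5.
- **Strain.** The nine-membered ring O–C3–C4–C5–C6–C7–C8–C9–C10 therefore has the strain of a trans-cycloalkene. Every closure done on the bridged system has to pay for that strain.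
- **Stereocentres.** Five contiguous centres (6R,7S,8S,9R,10S) line the saturated half: a trans-fused lactone at C6/C7, a threo diol at C8/C9 and a fully substituted C10.
- **Control.** C6 can control C7 within a five-membered ring, and C9 can control C8 and C10. Nothing ties the C6/C7 pair to the C8–C10 triad except the C7–C8 bond.
- **Fragile groups.** These are the α-methylene lactone (Michael and Heck acceptor), the dienone-like furanone, the β-hydroxy ketone C9–C10–C1 (retro-aldol) and the 8-ester/9-OH pair (acyl migration).
- **Feature that makes the key step possible.** C3 is shared by the furanone ring and the ten-membered ring and carries no hydrogen, no branch and no stereochemistry. It sits at the ketone oxidation level between the vinylic C4 and C2. The furanone is the cyclodehydrated hydrate of the ynone C3(=O)–C2≡C1–C10(OH), so C3 can be delivered as carbon monoxide.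

## Retrosynthesis

**28 ⇒ 27 ⇒ 26.** The O8–acyl bond and the two acetal C–O bonds are cut. Putting the ester on last avoids acyl migration during the route. It also lets O8 and O9 travel as one trans-dioxolane, which removes a rotor. The forward step must acylate O8 in diol 27 and leave O9 alone. O9 is neopentylic (next to C10) and can hydrogen-bond to the C1 ketone.

**26 ⇒ 24.** C11=C13 is masked as the dimethylamine adduct. This removes the best Michael, Heck and acylpalladation acceptor before any palladium, amine or water is used. Unmasking needs only methylation and bicarbonate.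

**24 ⇒ 23 ⇒ 22 ⇒ 21 + CO (key).** The bonds C3–O10, C2–C3 and C3–C4 are cut, and C3 leaves as CO.
- The neighbouring cuts are worse. C4=C5 would have to close on the bridged ring. C6–C7, C7–C8 and C9–C10 would create stereocentres under macrocyclic constraint.
- The ring is closed as the unbridged ynone 22. The bridge follows and is driven by hydration of an alkyne.
- Precursor 21 has neither the macrocycle nor the furanone. It is an open chain carrying a (Z)-vinyl iodide and a tertiary propargylic alcohol.

**21 ⇒ 20 ⇒ 18.** The C11–C13 bond (Mannich) and the alkyne C–Si bond are cut. Both forward reactions are routine. The silyl group is present only so that the lactone enolate is the sole carbon nucleophile.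

**18 ⇒ 9 + 17.** The C7–C8 bond is cut, the only link between the two stereochemical domains. A C8 dioxolanyl radical and a butenolide acceptor each carry their own control element. C9 directs C8 (trans-dioxolane) and C6 directs C7 (trans-lactone). A closed allylmetal transition state at this bond would give the 8-epimer. A neutral radical also spares the vinyl iodide, which a cuprate would not.

**9 ⇒ 8 ⇒ 5 ⇒ 4 ⇒ 2 ⇒ 1 (+ 6).** C10–C1, C10–C14 and the sacrificial C8–CO2H are traced back to L-tartrate 1. Its C2 and C3 become C8 and C9. One carboxyl carbon becomes C10 and the other is lost as CO2 in the coupling. The forward addition of acetylide 7 to ketone 5 must proceed under chelation control.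

**17 ⇒ 16 ⇒ 15 ⇒ 13 ⇒ 10 + 11.** The butenolide C7=C11 bond (metathesis), the ester, the C4–I bond and the C5–C6 bond are cut. The Z geometry of C4=C5 is fixed on a six-carbon fragment by hydroxyl-directed hydroalumination. It is never at risk afterwards.

## Roads not taken

**Alternative 1:** cut C4=C5 (the most obvious route).
- Forward step: ring-closing metathesis of diene A1, which carries the finished furanone and lactone.
- It would have to make a trisubstituted Z-alkene from an electron-poor isopropenylfuranone, directly on the bridged nine-membered oxacycle.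
- Loss of ethene is the only driving force, and the reaction is reversible.
- The exocyclic methylene group competes for the catalyst.
- A1 already contains all five stereocentres on a preformed furanone, so nothing is saved in the run-up.

**Alternative 2:** cut C6–C7.
- Forward step: intramolecular Barbier or chromium allylation of aldehyde/allyl bromide A2 to the ten-membered ynone lactone A3, followed by transannular cycloisomerisation.
- It forms the ring and the lactone together, but C6 and C7 are then set inside the macrocyclisation.
- The intrinsic closed-transition-state preference of a (Z)-2-(bromomethyl)enoate is syn, which means a cis-lactone.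
- A2 combines an enal, an ynone and an allyl bromide in one linear fifteen-carbon chain that must survive a reducing metal.
- The chosen plan sets C6/C7 on a five-membered ring and closes the macrocycle at stereochemically blank carbons.

**Alternative 3:** cut C9–C10 (the aldol retron).
- Forward step: ring closure of aldehyde A4 through its 3-silyloxyfuran A5. This would set C9 and C10 together.
- The closure goes straight to the strained bridged system.
- An aldol is close to thermoneutral, and retro-aldol would release both the strain and an aromatic 3-hydroxyfuran.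
- The natural C9/C10 relation needs a closed transition state with the aldehyde substituent axial, and the anti-Felkin sense at C8.
- The α-acyloxy aldehyde is labile.
- The chosen plan pays for the strain with CO insertion and alkyne hydration, both strongly downhill.

Key step: step 13

Assumption: (R)-BINOL is taken to give the (S)-carbinol 13, by analogy with the sense known for aryl and alkenyl aldehydes. If the sense were opposite, the other ligand enantiomer would be used.

## Steps

**Step 1**
Reactants: 1 dimethyl (4R,5R)-2,2-dimethyl-1,3-dioxolane-4,5-dicarboxylate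
Product: 2 (4R,5R)-5-(methoxycarbonyl)-2,2-dimethyl-1,3-dioxolane-4-carboxylic acid
Conditions: KOH (1.0 equiv), MeOH, 0 to 25 °C; then aq. HCl to pH 3
Reagents that add atoms: potassium hydroxide, [K+].[OH-]
Why: Half-saponification of a C2-symmetric diester, in which the first carboxylate slows the second hydrolysis; the two esters are homotopic, so one mono-acid results, and the trans-dioxolane is the stable epimer.

**Step 2**
Reactants: 2 mono-acid
Product: 4 methyl (4R,5R)-5-[methoxy(methyl)carbamoyl]-2,2-dimethyl-1,3-dioxolane-4-carboxylate, via acyl imidazolide 3 (not isolated)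
Conditions: carbonyldiimidazole, CH2Cl2, 0 °C; then MeNH(OMe)·HCl, 25 °C
Reagents that add atoms: N,O-dimethylhydroxylamine hydrochloride, CNOC.Cl
Why: Standard Weinreb amide formation through the acyl imidazolide; no base strong enough to epimerise C9 is present.

**Step 3**
Reactants: 4 Weinreb amide ester
Product: 5 methyl (4R,5R)-5-acetyl-2,2-dimethyl-1,3-dioxolane-4-carboxylate
Conditions: MeMgBr (1.05 equiv), THF, −78 °C; then H2O
Reagents that add atoms: methylmagnesium bromide, C[Mg]Br
Why: Weinreb ketone synthesis; the chelated tetrahedral adduct stops at the ketone stage, and at −78 °C the amide should be attacked before the methyl ester.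

**Step 4**
Reactants: 5 methyl ketone; 6 ethynyltriisopropylsilane
Product: 8 methyl (4R,5R)-5-[(2R)-2-hydroxy-4-(triisopropylsilyl)but-3-yn-2-yl]-2,2-dimethyl-1,3-dioxolane-4-carboxylate, via alkynylmagnesium bromide 7 (not isolated)
Conditions: 6, EtMgBr, THF, 25 °C; then 5, MgBr2·OEt2, CH2Cl2, −78 °C; then H2O
Reagents that add atoms: none
Why: Chelation-controlled (Cram chelate) 1,2-addition, in which magnesium ties the ketone oxygen to O9, C8 shields one face and the acetylide enters from the side of H9, setting C10 as in the target. The ketone reacts before the ester at −78 °C.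

**Step 5**
Reactants: 8 ester
Product: 9 (4R,5R)-5-[(2R)-2-hydroxy-4-(triisopropylsilyl)but-3-yn-2-yl]-2,2-dimethyl-1,3-dioxolane-4-carboxylic acid
Conditions: LiOH, THF/H2O, 0 to 25 °C; then aq. HCl to pH 3
Reagents that add atoms: lithium hydroxide, [Li+].[OH-]
Why: Mild saponification; the triisopropylsilyl alkyne survives hydroxide, and the trans relation at C8/C9 is the thermodynamic one.

**Step 6**
Reactants: 10 acrolein; 11 propyne
Product: 13 (3S)-hex-1-en-4-yn-3-ol, via ethyl(propynyl)zinc 12 (not isolated)
Conditions: 11, ZnEt2, (R)-BINOL (20 mol %), Ti(OiPr)4 (50 mol %), Et2O, 25 °C; then 10, 0 °C; then H2O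
Reagents that add atoms: none
Why: Catalytic enantioselective alkynylzinc addition to an aldehyde (BINOL–titanium type), known for α,β-unsaturated aldehydes; the ligand sets C6.

**Step 7**
Reactants: 13 enynol
Product: 15 (3S,4Z)-5-iodohexa-1,4-dien-3-ol, via cyclic alkenylaluminate 14 (not isolated)
Conditions: NaAlH2(OCH2CH2OCH3)2, Et2O, 0 °C; then I2, THF, −78 °C; then H2O
Reagents that add atoms: iodine, [I][I]
Why: Hydroxyl-directed trans-hydroalumination of a propargylic alcohol, then iodinolysis with retention. Aluminium ends on the distal carbon C4 within five-membered ring 14, so iodine is cis to C6 and the Z geometry of C4=C5 is fixed here.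

**Step 8**
Reactants: 15 iododienol
Product: 16 (3S,4Z)-5-iodohexa-1,4-dien-3-yl prop-2-enoate
Conditions: acryloyl chloride, Et3N, CH2Cl2, 0 °C
Reagents that add atoms: acryloyl chloride, C=CC(=O)Cl
Why: Simple O-acylation; the C–O bond at C6 is not touched.

**Step 9**
Reactants: 16 acrylate
Product: 17 (5S)-5-[(1Z)-2-iodoprop-1-en-1-yl]furan-2(5H)-one
Conditions: second-generation Grubbs catalyst (H2IMes)(PCy3)Cl2Ru=CHPh (5 mol %), CH2Cl2, 40 °C
Reagents that add atoms: none
Why: Ring-closing metathesis of an allylic acrylate to a butenolide; only the two monosubstituted alkenes take part, and the trisubstituted iodoalkene is inert.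

**Step 10**
Reactants: 9 acid; 17 butenolide
Product: 18 (4S,5S)-4-{(4S,5R)-5-[(2R)-2-hydroxy-4-(triisopropylsilyl)but-3-yn-2-yl]-2,2-dimethyl-1,3-dioxolan-4-yl}-5-[(1Z)-2-iodoprop-1-en-1-yl]oxolan-2-one
Conditions: Ir[dF(CF3)ppy]2(dtbbpy)PF6 (1 mol %), K2HPO4, DMF, 450 nm LEDs, 25 °C
Reagents that add atoms: none
Why: Decarboxylative Giese addition under photoredox catalysis, in which excited trivalent iridium oxidises the carboxylate and divalent iridium reduces the adduct radical. The C8 dioxolanyl radical bonds anti to the C9 substituent (trans-dioxolane), and the butenolide is attacked at C7 anti to the C6 substituent (trans-lactone). The saturated product cannot accept a second radical.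

**Step 11**
Reactants: 18 lactone
Product: 20 the (3R,4S,5S)-3-[(dimethylamino)methyl] derivative of 18 (CH2NMe2 at C11, trans to C8), via dilithium enolate alkoxide 19 (not isolated)
Conditions: LiN(SiMe3)2 (2.2 equiv), THF, −78 °C; then [CH2=NMe2]I; then H2O
Reagents that add atoms: N,N-dimethylmethyleneiminium iodide, C=[N+](C)C.[I-]
Why: Mannich aminomethylation of a lactone enolate with Eschenmoser's salt, from the face opposite C8. The C11 centre is temporary, and the product is the masked form of the methylene lactone.

**Step 12**
Reactants: 20 silylalkyne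
Product: 21 the terminal alkyne (20 with C2–H in place of C2–Si)
Conditions: Bu4NF, AcOH, THF, 0 °C
Reagents that add atoms: none
Why: Buffered fluoride protodesilylation of an alkynylsilane; the lactone, vinyl iodide and acetonide are inert.

**Step 13**
Reactants: 21 (Z)-vinyl iodide/tertiary propargylic alcohol
Product: 24 the oxygen-bridged ten-membered furanone bearing the 8,9-acetonide and the C11 (dimethylamino)methyl group (C6–C10 as in the target), via cyclic ynone 22 (not isolated), via hydroxy diketone 23 (not isolated)
Conditions: PdCl2(PPh3)2 (10 mol %), CuI (5 mol %), Et3N, CO (1 atm), THF, 25 °C, 21 added over 12 h (final 1 mM); then H2O, 50 °C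
Reagents that add atoms: carbon monoxide, [C-]#[O+] (gives C3); water, O (gives the C1 carbonyl oxygen)
Why: Proposed new method: a carbonylative Sonogashira-type coupling is run as a macrocyclisation and joined in one flask to the amine- and water-mediated isomerisation of the resulting 4-hydroxy-2-ynone to a 3(2H)-furanone; the closest known reactions are the intermolecular one-pot union of an aryl or vinyl iodide, CO and a tertiary propargylic alcohol in aqueous triethylamine, and carbonylative cross-coupling macrocyclisations of vinyl electrophiles to eleven-membered and larger enones. Zerovalent palladium inserts into C4–I with retention of the Z geometry, CO inserts to give the acyl complex of divalent palladium, the copper acetylide of C2 transmetalates, and reductive elimination makes C2–C3. The ten-membered ring is thus closed by reductive elimination from an eleven-membered palladacycle, at carbons (C2, C3, C4) that carry no stereochemistry, and it is closed as the unbridged ynone 22, which is free of the trans-cycloalkene strain of the product. Triethylamine-assisted conjugate addition of water to C1, the β-carbon of the ynone, gives 23; O10 then adds to the C3 carbonyl (5-exo-trig) and loss of water gives the vinylogous ester 24, so the bridging strain is paid by the hydration of an alkyne and not by the ring closure. No stereocentre is made, and C6 to C11 are untouched because nothing more basic than triethylamine is present. Carbonylation has to beat direct coupling, which the substrate secures because the CO-free product would be a nine-membered enyne; ring closure has to beat oligomerisation, which slow addition and the two five-membered rings (lactone and trans-dioxolane, leaving only the C5–C6, C7–C8 and C9–C10 bonds free to rotate) should favour. The only hydroxyl group is the tertiary O10, too hindered to trap the acylpalladium, and the methylene group is masked as the amine, so no Heck or acylpalladation path to C11=C13 exists.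

**Step 14**
Reactants: 24 amine
Product: 26 the α-methylene lactone 8,9-acetonide, via ammonium iodide 25 (not isolated)
Conditions: MeI, CH2Cl2, 25 °C; then aq. NaHCO3
Reagents that add atoms: none
Why: Quaternisation followed by E1cB (Hofmann-type) loss of trimethylamine from a β-ammonio lactone, the usual mild unmasking of α-methylene lactones; C11 becomes trigonal, so its configuration is irrelevant.

**Step 15**
Reactants: 26 acetonide
Product: 27 the 8,9-diol
Conditions: CF3CO2H/H2O (9:1), CH2Cl2, 0 °C
Reagents that add atoms: none
Why: Acid hydrolysis of a strained trans-fused acetonide; acid avoids retro-aldol at C9–C10 and Michael addition to the lactone.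

**Step 16**
Reactants: 27 diol
Product: 28 the target, CNP0265772.2
Conditions: (iPrCO)2O (1.1 equiv), DMAP (10 mol %), pyridine, CH2Cl2, −20 °C
Reagents that add atoms: isobutyric anhydride, CC(C)C(=O)OC(=O)C(C)C
Why: Site-selective acylation; O9 is neopentylic (next to quaternary C10) and can hydrogen-bond to the C1 ketone, so O8 should react first, and low temperature suppresses acyl migration.

## Compound list

1 | dimethyl (4R,5R)-2,2-dimethyl-1,3-dioxolane-4,5-dicarboxylate | COC(=O)[C@@H]1OC(C)(C)O[C@H]1C(=O)OC | starting material
2 | (4R,5R)-5-(methoxycarbonyl)-2,2-dimethyl-1,3-dioxolane-4-carboxylic acid | COC(=O)[C@@H]1OC(C)(C)O[C@H]1C(=O)O | intermediate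
3 | methyl (4R,5R)-5-(imidazole-1-carbonyl)-2,2-dimethyl-1,3-dioxolane-4-carboxylate | COC(=O)[C@@H]1OC(C)(C)O[C@H]1C(=O)n2ccnc2 | intermediate
4 | methyl (4R,5R)-5-[methoxy(methyl)carbamoyl]-2,2-dimethyl-1,3-dioxolane-4-carboxylate | COC(=O)[C@@H]1OC(C)(C)O[C@H]1C(=O)N(C)OC | intermediate
5 | methyl (4R,5R)-5-acetyl-2,2-dimethyl-1,3-dioxolane-4-carboxylate | COC(=O)[C@@H]1OC(C)(C)O[C@H]1C(C)=O | intermediate
6 | ethynyltriisopropylsilane | C#C[Si](C(C)C)(C(C)C)C(C)C | starting material
7 | [(triisopropylsilyl)ethynyl]magnesium bromide | Br[Mg]C#C[Si](C(C)C)(C(C)C)C(C)C | intermediate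
8 | methyl (4R,5R)-5-[(2R)-2-hydroxy-4-(triisopropylsilyl)but-3-yn-2-yl]-2,2-dimethyl-1,3-dioxolane-4-carboxylate | COC(=O)[C@@H]1OC(C)(C)O[C@H]1[C@](C)(O)C#C[Si](C(C)C)(C(C)C)C(C)C | intermediate
9 | (4R,5R)-5-[(2R)-2-hydroxy-4-(triisopropylsilyl)but-3-yn-2-yl]-2,2-dimethyl-1,3-dioxolane-4-carboxylic acid | OC(=O)[C@@H]1OC(C)(C)O[C@H]1[C@](C)(O)C#C[Si](C(C)C)(C(C)C)C(C)C | intermediate
10 | acrolein | C=CC=O | starting material
11 | propyne | CC#C | starting material
12 | ethyl(prop-1-yn-1-yl)zinc | CC[Zn]C#CC | intermediate
13 | (3S)-hex-1-en-4-yn-3-ol | O[C@H](C#CC)C=C | intermediate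
14 | sodium cyclic alkenylaluminate (ring Al, O, C6, C5, C4) | C=C[C@H]1C=C(C)[Al-](OCCOC)(OCCOC)O1.[Na+] | intermediate
15 | (3S,4Z)-5-iodohexa-1,4-dien-3-ol | O[C@H](/C=C(/C)I)C=C | intermediate
16 | (3S,4Z)-5-iodohexa-1,4-dien-3-yl prop-2-enoate | C=CC(=O)O[C@H](/C=C(/C)I)C=C | intermediate
17 | (5S)-5-[(1Z)-2-iodoprop-1-en-1-yl]furan-2(5H)-one | O=C1O[C@H](/C=C(/C)I)C=C1 | intermediate
18 | (4S,5S)-4-{(4S,5R)-5-[(2R)-2-hydroxy-4-(triisopropylsilyl)but-3-yn-2-yl]-2,2-dimethyl-1,3-dioxolan-4-yl}-5-[(1Z)-2-iodoprop-1-en-1-yl]oxolan-2-one | C1C(=O)O[C@H](/C=C(/C)I)[C@H]1[C@@H]2OC(C)(C)O[C@H]2[C@](C)(O)C#C[Si](C(C)C)(C(C)C)C(C)C | intermediate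
19 | dilithium enolate alkoxide of 18 | [Li+].[Li+].C1=C([O-])O[C@H](/C=C(/C)I)[C@H]1[C@@H]2OC(C)(C)O[C@H]2[C@](C)([O-])C#C[Si](C(C)C)(C(C)C)C(C)C | intermediate
20 | (3R,4S,5S)-3-[(dimethylamino)methyl] derivative of 18 | CN(C)C[C@@H]1C(=O)O[C@H](/C=C(/C)I)[C@H]1[C@@H]2OC(C)(C)O[C@H]2[C@](C)(O)C#C[Si](C(C)C)(C(C)C)C(C)C | intermediate
21 | terminal alkyne from 20 (cyclisation precursor) | CN(C)C[C@@H]1C(=O)O[C@H](/C=C(/C)I)[C@H]1[C@@H]2OC(C)(C)O[C@H]2[C@](C)(O)C#C | intermediate
22 | ten-membered (4Z)-3-oxo-1-yne with 10-OH, 8,9-acetonide, 6,12-lactone and C11 CH2NMe2 | CN(C)C[C@@H]1C(=O)O[C@@H]2/C=C(/C)C(=O)C#C[C@@](C)(O)[C@@H]3OC(C)(C)O[C@H]3[C@@H]12 | intermediate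
23 | the corresponding ten-membered 10-hydroxy-1,3-dione | CN(C)C[C@@H]1C(=O)O[C@@H]2/C=C(/C)C(=O)CC(=O)[C@@](C)(O)[C@@H]3OC(C)(C)O[C@H]3[C@@H]12 | intermediate
24 | 3,10-oxygen-bridged furanone with 8,9-acetonide and C11 CH2NMe2 | CN(C)C[C@@H]1C(=O)O[C@@H]2/C=C(/C)C3=CC(=O)[C@@](C)(O3)[C@@H]4OC(C)(C)O[C@H]4[C@@H]12 | intermediate
25 | trimethylammonium iodide of 24 | C[N+](C)(C)C[C@@H]1C(=O)O[C@@H]2/C=C(/C)C3=CC(=O)[C@@](C)(O3)[C@@H]4OC(C)(C)O[C@H]4[C@@H]12.[I-] | intermediate
26 | α-methylene lactone 8,9-acetonide | C=C1C(=O)O[C@@H]2/C=C(/C)C3=CC(=O)[C@@](C)(O3)[C@@H]4OC(C)(C)O[C@H]4[C@@H]12 | intermediate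
27 | 8,9-diol | C=C1C(=O)O[C@@H]2/C=C(/C)C3=CC(=O)[C@@](C)(O3)[C@H](O)[C@@H](O)[C@@H]12 | intermediate
28 | CNP0265772.2 (8-O-isobutyrate, 9-OH) | C=C1C(=O)O[C@@H]2/C=C(/C)C3=CC(=O)[C@@](C)(O3)[C@H](O)[C@@H](OC(=O)C(C)C)[C@@H]12 | target

## Count and risks

Total: 16 steps. Longest linear sequence: 12 steps (steps 1–5 and 10–16).

**Step 13 (key, new method).**
- What may go wrong: intermolecular acyl transfer (oligomerisation) may outrun ring closure, because the acylpalladium and acetylide ends meet slowly in a ten-membered transition state. The hydration stage may also stall at 50 °C.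
- Fallback, known reactions only, setting out from 20: reductive carbonylation of the vinyl iodide (Pd(PPh3)4, CO, Bu3SnH) gives the (Z)-enal F1. AgF with N-iodosuccinimide turns the silylalkyne into the iodoalkyne F2.
- A Nozaki–Hiyama–Kishi closure (CrCl2, catalytic NiCl2, THF/DMF, high dilution) then gives the cyclic carbinol F3. This closure is established for ten-membered propargylic alcohols and tolerates lactones.
- Dess–Martin oxidation gives 22, now isolated. Et2NH adds to give the enaminone F4, and aqueous acetic acid hydrolyses and cyclises it to 24, where the route is rejoined.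

**Step 10.**
- What may go wrong: erosion of the C6 configuration by γ-deprotonation of the doubly allylic butenolide under phosphate. Reductive loss of iodine and modest facial bias from the flat iodopropenyl group are also possible.
- Fallback, setting out from 9: commercial (S)-5-(hydroxymethyl)furan-2(5H)-one is silylated to the tert-butyldiphenylsilyl ether F5. Its bulky, non-conjugating group is a proven director.
- The same decarboxylative addition of 9 gives the adduct F6. HF·pyridine frees the primary alcohol F7, and Dess–Martin oxidation gives the aldehyde F8.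
- A Stork–Zhao-type olefination with (1-iodoethylidene)triphenylphosphorane gives the (Z)-iodoalkene 18, where the route is rejoined. Steps 6–9 are then not needed.

**Step 4.**
- What may go wrong: competition between chelated and non-chelated (Felkin–Anh) addition, since a dioxolane oxygen is a mediocre ligand. This would lower the selectivity at C10.
- Fallback, setting out from 4: the order of the two carbon nucleophiles is reversed. Reagent 7 adds to the Weinreb amide to give the ynone F9.
- Methyl is then delivered by the non-chelating MeTi(OiPr)3 under Felkin–Anh control. With the substituents exchanged, this leads to the same C10 configuration, and the route is rejoined at 8.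

**Step 6.**
- What may go wrong: low enantioselectivity with so small an enal, and polymerisation of acrolein under Lewis acid.

**Step 16.**
- What may go wrong: acylation at O9, double acylation, or base-induced O8 to O9 migration.
- Fallback, setting out from 27: the diol is activated instead of the acyl donor. Bu2SnO gives the stannylene acetal F10.
- Isobutyryl chloride at 0 °C, without amine base, should acylate the less hindered tin-bound oxygen O8, giving 28.

## Further compounds

F1 | step 13 | (Z)-enal from 20 (CHO in place of I) | CN(C)C[C@@H]1C(=O)O[C@H](/C=C(/C)C=O)[C@H]1[C@@H]2OC(C)(C)O[C@H]2[C@](C)(O)C#C[Si](C(C)C)(C(C)C)C(C)C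
F2 | step 13 | iodoalkyne enal | CN(C)C[C@@H]1C(=O)O[C@H](/C=C(/C)C=O)[C@H]1[C@@H]2OC(C)(C)O[C@H]2[C@](C)(O)C#CI
F3 | step 13 | ten-membered C3 carbinol (C3 epimers) | CN(C)C[C@@H]1C(=O)O[C@@H]2/C=C(/C)C(O)C#C[C@@](C)(O)[C@@H]3OC(C)(C)O[C@H]3[C@@H]12
F4 | step 13 | C1 diethylamino enaminone of 22 | CN(C)C[C@@H]1C(=O)O[C@@H]2/C=C(/C)C(=O)C=C(N(CC)CC)[C@@](C)(O)[C@@H]3OC(C)(C)O[C@H]3[C@@H]12
F5 | step 10 | (5S)-5-[(tert-butyldiphenylsilyloxy)methyl]furan-2(5H)-one | O=C1O[C@H](CO[Si](c2ccccc2)(c2ccccc2)C(C)(C)C)C=C1
F6 | step 10 | radical adduct of 9 and F5 | C1C(=O)O[C@H](CO[Si](c2ccccc2)(c2ccccc2)C(C)(C)C)[C@H]1[C@@H]3OC(C)(C)O[C@H]3[C@](C)(O)C#C[Si](C(C)C)(C(C)C)C(C)C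
F7 | step 10 | primary alcohol from F6 | C1C(=O)O[C@H](CO)[C@H]1[C@@H]3OC(C)(C)O[C@H]3[C@](C)(O)C#C[Si](C(C)C)(C(C)C)C(C)C
F8 | step 10 | C5 aldehyde from F7 | C1C(=O)O[C@H](C=O)[C@H]1[C@@H]3OC(C)(C)O[C@H]3[C@](C)(O)C#C[Si](C(C)C)(C(C)C)C(C)C
F9 | step 4 | methyl (4R,5R)-2,2-dimethyl-5-[3-(triisopropylsilyl)prop-2-ynoyl]-1,3-dioxolane-4-carboxylate | COC(=O)[C@@H]1OC(C)(C)O[C@H]1C(=O)C#C[Si](C(C)C)(C(C)C)C(C)C
F10 | step 16 | 8,9-O-dibutylstannylene acetal of 27 | C=C1C(=O)O[C@@H]2/C=C(/C)C3=CC(=O)[C@@](C)(O3)[C@@H]4O[Sn](CCCC)(CCCC)O[C@H]4[C@@H]12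
A1 | alternative 1 | metathesis diene (5-isopropenylfuranone, C6 vinyl lactone) | C=C1C(=O)O[C@H](C=C)[C@H]1[C@H](OC(=O)C(C)C)[C@@H](O)[C@]2(C)OC(C(C)=C)=CC2=O
A2 | alternative 2 | open-chain enal/ynone/(Z)-2-(bromomethyl)enoate | COC(=O)/C(CBr)=C/[C@@H]1OC(C)(C)O[C@H]1[C@](C)(O)C(=O)C#C/C(C)=C\C=O
A3 | alternative 2 | ten-membered 1-oxo-2-yne lactone | C=C1C(=O)O[C@@H]2/C=C(/C)C#CC(=O)[C@@](C)(O)[C@@H]3OC(C)(C)O[C@H]3[C@@H]12
A4 | alternative 3 | C9 aldehyde with 2-methyl-3(2H)-furanone (C10 epimers) | C=C1C(=O)O[C@H](/C=C(/C)C2=CC(=O)C(C)O2)[C@H]1[C@H](OC(=O)C(C)C)C=O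
A5 | alternative 3 | 3-(tert-butyldimethylsilyloxy)furan of A4 | C=C1C(=O)O[C@H](/C=C(/C)c2cc(O[Si](C)(C)C(C)(C)C)c(C)o2)[C@H]1[C@H](OC(=O)C(C)C)C=O
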